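Its constants were set for the occasion.

Follow one molecule.

solid substrate 0.50 M; gas 200 mM (held); time 30 h

* how much target and solid product together there is at 30 h, in percent of the solid substrate charged
* concentration of dissolved substrate in solution at 30 h, in percent of saturation

- in percentages every species weighs as the solid substrate in it: one side product counts as two
- for target the solid product is counted in
- two of one species on the left: rate k times its square, two consumed each time
- as a solid, counted per litre of solution: solid substrate, solid product
- at the start none of partner is dissolved
- at the start none of the solid substrate is in solution
- dissolved substrate means what is dissolved; the solid is not counted in it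
- run time (flask): 30 h

    solid substrate ⇌ dissolved substrate, rate k1*(cs1 - [dissolved substrate]) while solid is left; crystals form when [dissolved substrate] > cs1 (cs1 = 0.19 M, k1 = 0.097 min⁻¹)
    dissolved substrate + partner → target (k2 = 0.012 M⁻¹ min⁻¹)
    2 dissolved substrate → side product (k3 = 0.013 M⁻¹ min⁻¹)
    solid product ⇌ target, rate k4*(cs4 - [target]) while solid is left; crystals form when [target] > cs4 (cs4 = 0.16 M, k4 = 0.11 min⁻¹)
    gas ⇌ partner, rate k5*(csat - [partner]) (k5 = 0.0039 min⁻¹, csat = 200 mM)
    partner → decomposed reagent (k6 = 7.2 × 10⁻⁵ min⁻¹)
    partner ⇌ dormant form (K7 = 4.0, k7 = 0.0033 min⁻¹)

A molecule of dissolved substrate in this flask meets a fork: with partner it becomes target, with a second dissolved substrate it becomes side product. In the first instants the solution fills towards saturation with a half-time of 7.15 min, the solid delivering 0.0184 M min⁻¹ into an empty solution against the 9.39 × 10⁻⁴ M min⁻¹ that the side step draws at saturation, so c(dissolved substrate) climbs to about 0.19 M and stays near it while solid lasts.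

Partner starts at zero and at first enters from the gas at 0.0468 M h⁻¹. It leaves by the way back to the gas, to the dormant form and to target. Dividing that supply by those first-order losses gives c(partner) of about 0.0823 M. We crudely hold it there, which makes the target exit pseudo-first-order. Then at c(dissolved substrate) = 0.0380 M the two exits are equally likely. We call this the even-odds concentration E: the target constant times c(partner), over 2 times the side constant. A molecule's chance of target is E/(E + c(dissolved substrate)).

In the middle, at saturation, that chance is 16.7 %. The 0.310 M beyond saturation passes this fork and yields 0.0516 M of target, taking about 4.59 h.

At the end, with no solid by our count, c(dissolved substrate) falls and the chance improves. Summing it down the fall gives E times the natural logarithm of 6.00, or 0.0681 M. Our total of 0.120 M stays below the solubility of target, 0.16 M, so no solid product forms, and we commit to 23.9 %. Meanwhile the chance of side product shrinks exponentially at the pseudo-first-order rate, reaching 0.185 at the end of the run, which means 4.54 % of saturation.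

The forecast said 20 % (16 % to 25 %) of the charge as target and solid product, and 3 % (2 % to 4.5 %) of saturation, since “most substrate goes to side product”; our figures stand above both.

The flask gives 22.3 % of the charge as target and solid product, and 2.82 % of saturation.

Partner in this flask was not steady at our level: it stood at 0.0685 M after 3.00 h and 0.145 M after 30.0 h. With that last value E goes from our 0.0380 M to 0.0668 M, well above the c(dissolved substrate) of 0.00536 M, so a molecule then has a 92.6 % chance of target.

The neighbour flask is charged with 0.12 M of solid substrate, less than its solubility of 0.19 M, so we reckon the falling stage by itself: our first E of 0.0380 M gives 0.0542 M of target, or 45.1 % of its charge. The simulation of that neighbour flask gives 40.7 %, with 2.4 % of its charge still there as substrate.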